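**Plan**
1. Enabling feature: C7, the CH(butyl) carbon, is bonded to the ring B carbon that lies between the two phenolic C–O carbons, and C20 sits the same way on ring A. An aryl–CH bond ortho to a phenol oxygen is what an aryl allyl ether (3,3) shift leaves behind, with the saturated four-carbon arm starting as an (E)-alk-1-enyl group.
2. Cuts, in retrosynthetic order: the carbamate C–O bonds; the C–Cl bonds of the CHCl2 end (from a CH2OBn end); ring B–C7 (Claisen contraction of a 24-membered aryl allyl ether); O–Cb of that ether (Mitsunobu macrocyclisation); ring A–C20 (open-chain Mitsunobu/Claisen pair); the two allylic C=C bonds (cross metathesis); C3–C4 and C16–C17 (copper-catalysed alkyl coupling); C1–C2 and C14–C15 (aldol).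
3. Forward: one arene building block from 3,5-dihydroxybenzaldehyde serves as both halves. The halves are joined at a ring A oxygen and the link is moved to carbon (C20). The 24-membered ring is then closed at a ring B oxygen, and the shift to C7 contracts it to the 22-membered paracyclophane.
4. Stereochemistry: C1/C2 and C14/C15 come from an Evans syn aldol with the (R)-benzyloxazolidinone. C20 comes from (S)-5-(benzyloxy)pent-1-en-3-ol (Sharpless kinetic resolution) and C7 from (R)-pent-1-en-3-ol (from (R)-1,2-epoxybutane), each by Mitsunobu inversion and then suprafacial 1,3-transfer through a chair.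
5. Regiocontrol: before each shift the arene carries bromine on both carbons flanking its carbinol side chain, so only the carbon between the oxygens is open. All four bromines leave with the benzyl group by hydrogenolysis before chlorine is introduced.

Key step: step 21

Labels: C1 = carbinol CH on ring A, C2 = CHMe, C3–C6 = CH2, C7 = CH on ring B. C14 = carbinol CH on ring B, C15 = CHMe, C16–C19 = CH2, C20 = CH on ring A. Ca and Cb are the first and second carbon of the four-carbon arm on C7. TBS = tert-butyldimethylsilyl, MOM = methoxymethyl, Bn = benzyl.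
Assumption: the SMILES is taken literally (1R,2S,7S,14R,15S,20S). Butyl ranks below and 4,4-dichlorobutyl above the ring chain, so equal descriptors mean opposite spatial sense at C7 and C20, and the two allylic alcohols are needed with opposite sense (R for the C7 arm, S for the C20 arm).

Step 1
Reactants: 1 3,5-dihydroxybenzaldehyde
Product: 2 3-hydroxy-5-(methoxymethoxy)benzaldehyde
Conditions: MOMCl (1.0 equiv), iPr2NEt, CH2Cl2/THF, 0 °C to rt
Reagents that add atoms: chloromethyl methyl ether (MOMCl), COCCl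
Why: Williamson-type O-alkylation of one of two equivalent phenols with one equivalent of MOMCl should give the mono-ether, which is separable from the diol and the bis-ether.

Step 2
Reactants: 2 3-hydroxy-5-(methoxymethoxy)benzaldehyde
Product: 3 3-(TBS-oxy)-5-(MOM-oxy)benzaldehyde
Conditions: TBSCl, imidazole, DMF, rt
Reagents that add atoms: tert-butyldimethylsilyl chloride (TBSCl), CC(C)(C)[Si](C)(C)Cl
Why: Standard phenol silylation installs a mask that bifluoride can later remove without touching alkyl silyl ethers or MOM groups.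

Step 3
Reactants: 3 3-(TBS-oxy)-5-(MOM-oxy)benzaldehyde; 4 (R)-4-benzyl-3-propionyloxazolidin-2-one
Product: 7 (R)-4-benzyl-3-[(2R,3R)-3-hydroxy-2-methyl-3-(3-TBSO-5-MOMO-phenyl)propanoyl]oxazolidin-2-one, via dibutylboron Z-enolate 5 (not isolated), via dibutylboron aldolate 6 (not isolated)
Conditions: 4, nBu2BOTf, Et3N, CH2Cl2, 0 °C; 3, −78 to 0 °C; pH 7 buffer, MeOH, 30% H2O2, 0 °C
Reagents that add atoms: none
Why: Evans syn aldol reaction, in which the Z-boron enolate reacts through a closed chair on the enolate face left open by the (R)-benzyl group, setting the carbinol carbon (later C1 and C14) as R and the methyl carbon (later C2 and C15) syn to it.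

Step 4
Reactants: 7 syn aldol adduct
Product: 8 3-O-TBS ether of 7
Conditions: TBSOTf, 2,6-lutidine, CH2Cl2, −78 to 0 °C
Reagents that add atoms: tert-butyldimethylsilyl triflate (TBSOTf), CC(C)(C)[Si](C)(C)OS(=O)(=O)C(F)(F)F
Why: Silyl triflate silylation under a non-nucleophilic base protects the secondary benzylic alcohol and blocks retro-aldol cleavage.

Step 5
Reactants: 8 silylated aldol adduct
Product: 9 (2S,3R)-2-methyl-3-(TBS-oxy)-3-(3-TBSO-5-MOMO-phenyl)propan-1-ol
Conditions: LiBH4, MeOH (1 equiv), THF, 0 °C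
Reagents that add atoms: none
Why: Reductive cleavage of the N-acyloxazolidinone with LiBH4 gives the primary alcohol (C3) without touching either stereocentre and returns the auxiliary.

Step 6
Reactants: 9 primary alcohol
Product: 10 (1R,2R)-3-iodo-2-methyl-1-(3-TBSO-5-MOMO-phenyl)propyl TBS ether
Conditions: I2, PPh3, imidazole, CH2Cl2, 0 °C to rt
Reagents that add atoms: iodine, [I][I]
Why: Appel-type iodination converts the unhindered primary alcohol under neutral conditions (the descriptor at the methyl carbon changes by priority only).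

Step 7
Reactants: 10 primary iodide; 11 5-bromopent-1-ene
Product: 13 (1R,2S)-2-methyl-1-(3-TBSO-5-MOMO-phenyl)oct-7-enyl TBS ether, via pent-4-enylmagnesium bromide 12 (not isolated)
Conditions: 11, Mg, THF; then 10, Li2CuCl4 (5 mol %), THF, −20 to 0 °C
Reagents that add atoms: none
Why: Li2CuCl4-catalysed cross-coupling of an alkyl Grignard reagent with a primary iodide forms C3–C4 (and C16–C17) and delivers the chain with its terminal alkene in one operation.

Step 8
Reactants: 13 building block for both halves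
Product: 14 3-[(1R,2S)-2-methyl-1-(TBS-oxy)oct-7-enyl]-5-(MOM-oxy)phenol
Conditions: KHF2, MeOH, rt
Reagents that add atoms: none
Why: Bifluoride desilylation cleaves the phenolic silyl ether much faster than the hindered secondary alkyl silyl ether.

Step 9
Reactants: 14 phenol
Product: 15 2,4-dibromo-3-[(1R,2S)-2-methyl-1-(TBS-oxy)oct-7-enyl]-5-(MOM-oxy)phenol (ring A half)
Conditions: NBS (2.05 equiv), MeCN, −20 to 0 °C, dark
Reagents that add atoms: N-bromosuccinimide (NBS), O=C1CCC(=O)N1Br
Why: Electrophilic aromatic bromination of a 5-alkylresorcinol derivative goes to the two carbons next to the alkyl group (each para to one oxygen) before the carbon between the oxygens, and the phenol ring reacts far faster than the terminal alkene.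

Step 10
Reactants: 16 3-(benzyloxy)propanal; 17 vinylmagnesium bromide
Product: 18 racemic 5-(benzyloxy)pent-1-en-3-ol
Conditions: THF, −78 to 0 °C; aq NH4Cl
Reagents that add atoms: none
Why: Grignard 1,2-addition at low temperature outruns β-elimination of benzyloxide.

Step 11
Reactants: 18 racemic 5-(benzyloxy)pent-1-en-3-ol
Product: 19 (S)-5-(benzyloxy)pent-1-en-3-ol
Conditions: Ti(OiPr)4 (10 mol %), D-(−)-DIPT (12 mol %), tBuOOH (0.6 equiv), 4 Å MS, CH2Cl2, −20 °C
Reagents that add atoms: none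
Why: Sharpless kinetic resolution, in which D-(−)-DIPT makes the (R)-alcohol epoxidise faster, so the (S)-alcohol should remain in high enantiomeric purity just past half conversion.

Step 12
Reactants: 13 building block for both halves; 19 (S)-5-(benzyloxy)pent-1-en-3-ol (3 equiv)
Product: 20 (3S,4E,10S,11R)-1-(benzyloxy)-10-methyl-11-(TBS-oxy)-11-(3-TBSO-5-MOMO-phenyl)undec-4-en-3-ol (ring B half)
Conditions: second-generation Hoveyda–Grubbs catalyst (H2IMes)Cl2Ru(=CH-2-iPrOC6H4) (5 mol %), CH2Cl2, 40 °C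
Reagents that add atoms: none
Why: Olefin cross metathesis of an unhindered terminal alkene with an excess of a secondary allylic alcohol should give the E-disubstituted alkene and leaves the carbinol centre untouched.

Step 13
Reactants: 15 ring A half (dibromophenol); 20 ring B half (allylic alcohol)
Product: 21 open-chain aryl (E)-allyl ether with the phenol oxygen of 15 on C3 of the undecenyl chain of 20 (ether carbon R)
Conditions: PPh3, DIAD, toluene, 0 °C to rt
Reagents that add atoms: none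
Why: Mitsunobu etherification, in which the acidic ortho-bromophenol displaces the activated secondary allylic alcohol by SN2 with inversion (S to R).

Step 14
Reactants: 21 open-chain aryl allyl ether
Product: 23 ring A phenol with C20 (S) on the carbon between OH and OMOM and an (E)-4-(benzyloxy)but-1-enyl arm, via ortho-dienone 22 (not isolated)
Conditions: PhNEt2, 180 °C, sealed tube, Ar
Reagents that add atoms: none
Why: Thermal aromatic Claisen rearrangement of an open-chain secondary (E)-allyl aryl ether, where the chair with the CH2CH2OBn group pseudo-equatorial carries the ether-carbon configuration suprafacially to C20 and gives the E-alkene, and the two bromines leave only the carbon between the oxygens open.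

Step 15
Reactants: 23 ring A phenol
Product: 24 ring A bis-MOM ether
Conditions: MOMCl, iPr2NEt, nBu4NI (cat.), CH2Cl2, 40 °C
Reagents that add atoms: chloromethyl methyl ether (MOMCl), COCCl
Why: O-alkylation of the acidic bromophenol masks ring A, so that ring B will later be the only phenol in the molecule.

Step 16
Reactants: 24 ring A bis-MOM ether
Product: 25 ring B phenol
Conditions: KHF2, MeOH/THF, rt
Reagents that add atoms: none
Why: Bifluoride desilylation removes the single aryl silyl ether and leaves both secondary alkyl TBS ethers, the MOM groups and the benzyl ether in place.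

Step 17
Reactants: 25 ring B phenol
Product: 26 ring B 2,4-dibromophenol
Conditions: NBS (2.05 equiv), MeCN/CH2Cl2, −20 °C, dark
Reagents that add atoms: N-bromosuccinimide (NBS), O=C1CCC(=O)N1Br
Why: Electrophilic aromatic bromination as in step 9, with ring A now hexasubstituted so that only the far more reactive free phenol ring B can take up bromine, at the two carbons flanking its side chain.

Step 18
Reactants: 27 (R)-1,2-epoxybutane
Product: 28 (R)-pent-1-en-3-ol
Conditions: Me3SI, nBuLi, THF, −10 °C to rt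
Reagents that add atoms: trimethylsulfonium iodide, C[S+](C)C.[I-]
Why: One-carbon homologation of a terminal epoxide to an allylic alcohol (opening at CH2 by dimethylsulfonium methylide, then loss of dimethyl sulfide) does not touch the stereocentre.

Step 19
Reactants: 26 ring B dibromophenol; 28 (R)-pent-1-en-3-ol (5 equiv)
Product: 29 seco compound with (E)-CH=CH-CH(OH)Et (carbinol R) at the end of the C1–C7 chain
Conditions: second-generation Hoveyda–Grubbs catalyst (H2IMes)Cl2Ru(=CH-2-iPrOC6H4) (5 mol %), CH2Cl2, 40 °C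
Reagents that add atoms: none
Why: Olefin cross metathesis picks the terminal alkene, because the internal alkene at C20 is shielded by the hexasubstituted ring A, and should give the E-allylic alcohol.

Step 20
Reactants: 29 seco compound
Product: 30 24-membered macrocyclic aryl (E)-allyl ether with the ring B oxygen on Cb (S)
Conditions: PPh3, DIAD, toluene, slow addition of 29 (final 1 mM), 0 °C to rt
Reagents that add atoms: none
Why: Intramolecular Mitsunobu etherification under high dilution closes the large ring end to end at an O–C bond by SN2 with inversion at Cb (R to S).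

Step 21
Reactants: 30 24-membered macrocyclic aryl allyl ether
Product: 32 22-membered [7.7]paracyclophane with (E)-but-1-enyl at C7 (7R) and a free ring B phenol, via ortho-dienone 31 (not isolated)
Conditions: PhNEt2 (0.02 M), 180 °C, sealed tube, Ar
Reagents that add atoms: none
Why: Proposed new method: heating should trigger a concerted (3,3) shift in which the O–Cb bond breaks while C7 bonds to the ring B carbon between the two oxygens, after which ortho-dienone 31 enolises irreversibly to phenol 32. The closest known reaction type is the thermal aromatic Claisen rearrangement of open-chain secondary (E)-allyl aryl ethers with 1,3-chirality transfer (step 14), and the new element is that allyl unit and arene belong to one macrocycle. The 22-membered ring is not closed end to end but arises by contraction of the 24-membered ring (O, Cb and Ca leave the perimeter and one more ring B carbon enters it), so the step is unimolecular and its rate does not depend on concentration. C7 is controlled by the S-configured ether carbon Cb, because in the chair with ethyl pseudo-equatorial the new bond forms on the allyl face that oxygen leaves, which gives the target's spatial arrangement at C7 (R while the arm is butenyl, S once it is butyl) and the E-butenyl group. Regioselectivity is secured by the bromines on the other ortho carbon and on the para carbon of ring B, which leave one hydrogen-bearing site and turn the O–Cb bond towards it, while allylic strain favours chair over boat and equatorial over axial ethyl and the long tethers of the large ring should not oppose that geometry.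

Step 22
Reactants: 32 paracyclophane phenol
Product: 33 tetra-MOM paracyclophane diene
Conditions: MOMCl, iPr2NEt, nBu4NI (cat.), CH2Cl2, 40 °C
Reagents that add atoms: chloromethyl methyl ether (MOMCl), COCCl
Why: O-alkylation masks the new phenol before the oxidation, chlorination and carbamoylation steps that it would not survive.

Step 23
Reactants: 33 tetra-MOM paracyclophane diene
Product: 34 saturated tetrabromide with butyl at C7 (7S) and 4-(benzyloxy)butyl at C20 (20S)
Conditions: TsNHNH2, NaOAc, DME/H2O, 85 °C, repeated charges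
Reagents that add atoms: none
Why: Diimide reduction transfers H2 in a concerted way without metal hydride intermediates, so the allylic and benzylic centres C7 and C20 cannot be scrambled by double-bond migration, and the C–Br and O–Bn bonds survive.

Step 24
Reactants: 34 saturated tetrabromide
Product: 35 bromine-free primary alcohol with 4-hydroxybutyl at C20
Conditions: H2 (1 atm), 10% Pd/C, NaOAc, EtOH/EtOAc, rt
Reagents that add atoms: none
Why: Catalytic hydrogenolysis removes the four blocking bromines and the benzyl ether in one operation, with NaOAc taking up HBr so that MOM and silyl ethers survive, and it is placed before any C–Cl bond exists.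

Step 25
Reactants: 35 primary alcohol
Product: 36 aldehyde with 4-oxobutyl at C20
Conditions: Dess–Martin periodinane, CH2Cl2, 0 °C to rt
Reagents that add atoms: none
Why: Dess–Martin oxidation stops at the aldehyde under near-neutral conditions that all protecting groups tolerate.

Step 26
Reactants: 36 aldehyde
Product: 38 gem-dichloride with 4,4-dichlorobutyl at C20, via hydrazone 37 (not isolated)
Conditions: N2H4·H2O (excess), MeOH, 4 Å MS, rt, concentrate; then CuCl2, Et3N, MeOH, 0 °C to rt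
Reagents that add atoms: copper dichloride (CuCl2), Cl[Cu]Cl
Why: Copper-mediated oxidative gem-dichlorination of an aldehyde hydrazone with loss of N2 runs under mild basic conditions compatible with MOM and TBS ethers.

Step 27
Reactants: 38 gem-dichloride
Product: 39 C1,C14-diol
Conditions: nBu4NF, AcOH, THF, rt to 40 °C
Reagents that add atoms: none
Why: Fluoride desilylation buffered with acetic acid frees both benzylic alcohols with retention and avoids base-induced loss of HCl from the CHCl2 group.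

Step 28
Reactants: 39 C1,C14-diol
Product: 41 C1,C14-bis(carbamate) tetra-MOM ether, via bis(N-trichloroacetylcarbamate) 40 (not isolated)
Conditions: Cl3CC(O)NCO, CH2Cl2, 0 °C; then K2CO3 (cat.), MeOH, rt
Reagents that add atoms: trichloroacetyl isocyanate, O=C=NC(=O)C(Cl)(Cl)Cl
Why: Carbamoylation with trichloroacetyl isocyanate followed by methanolysis of the trichloroacetyl group acylates at oxygen, so C1 and C14 keep their configuration.

Step 29
Reactants: 41 bis(carbamate) tetra-MOM ether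
Product: 42 CNP0135078.1
Conditions: HCl (about 1 M), MeOH, 35 °C
Reagents that add atoms: none
Why: Acid-catalysed acetal exchange removes the four aryl MOM groups, and the benzylic carbamates should hold because both ring oxygens are meta to the carbinol carbon and cannot stabilise a benzylic cation.

**Compound list**
1 | 3,5-dihydroxybenzaldehyde | O=Cc1cc(O)cc(O)c1 | starting material
2 | 3-hydroxy-5-(methoxymethoxy)benzaldehyde | O=Cc1cc(O)cc(OCOC)c1 | intermediate
3 | 3-(TBS-oxy)-5-(MOM-oxy)benzaldehyde | O=Cc1cc(OCOC)cc(O[Si](C)(C)C(C)(C)C)c1 | intermediate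
4 | (R)-4-benzyl-3-propionyloxazolidin-2-one | CCC(=O)N1[C@H](Cc2ccccc2)COC1=O | starting material
5 | dibutylboron Z-enolate of 4 | C/C=C(\OB(CCCC)CCCC)N1[C@H](Cc2ccccc2)COC1=O | intermediate
6 | dibutylboron aldolate (2R,3R) | O=C1OC[C@@H](Cc2ccccc2)N1C(=O)[C@H](C)[C@@H](OB(CCCC)CCCC)c1cc(OCOC)cc(O[Si](C)(C)C(C)(C)C)c1 | intermediate
7 | syn aldol adduct (2R,3R; auxiliary R) | O=C1OC[C@@H](Cc2ccccc2)N1C(=O)[C@H](C)[C@@H](O)c1cc(OCOC)cc(O[Si](C)(C)C(C)(C)C)c1 | intermediate
8 | 3-O-TBS ether of 7 | O=C1OC[C@@H](Cc2ccccc2)N1C(=O)[C@H](C)[C@@H](O[Si](C)(C)C(C)(C)C)c1cc(OCOC)cc(O[Si](C)(C)C(C)(C)C)c1 | intermediate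
9 | (2S,3R)-2-methyl-3-(TBS-oxy)-3-(3-TBSO-5-MOMO-phenyl)propan-1-ol | OC[C@H](C)[C@@H](O[Si](C)(C)C(C)(C)C)c1cc(OCOC)cc(O[Si](C)(C)C(C)(C)C)c1 | intermediate
10 | (1R,2R)-3-iodo-2-methyl-1-(3-TBSO-5-MOMO-phenyl)propyl TBS ether | IC[C@H](C)[C@@H](O[Si](C)(C)C(C)(C)C)c1cc(OCOC)cc(O[Si](C)(C)C(C)(C)C)c1 | intermediate
11 | 5-bromopent-1-ene | C=CCCCBr | starting material
12 | pent-4-enylmagnesium bromide | C=CCCC[Mg]Br | intermediate
13 | (1R,2S)-2-methyl-1-(3-TBSO-5-MOMO-phenyl)oct-7-enyl TBS ether | C=CCCCC[C@H](C)[C@@H](O[Si](C)(C)C(C)(C)C)c1cc(OCOC)cc(O[Si](C)(C)C(C)(C)C)c1 | intermediate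
14 | 3-[(1R,2S)-2-methyl-1-(TBS-oxy)oct-7-enyl]-5-(MOM-oxy)phenol | C=CCCCC[C@H](C)[C@@H](O[Si](C)(C)C(C)(C)C)c1cc(O)cc(OCOC)c1 | intermediate
15 | 2,4-dibromo-3-[(1R,2S)-2-methyl-1-(TBS-oxy)oct-7-enyl]-5-(MOM-oxy)phenol (ring A half) | C=CCCCC[C@H](C)[C@@H](O[Si](C)(C)C(C)(C)C)c1c(Br)c(O)cc(OCOC)c1Br | intermediate
16 | 3-(benzyloxy)propanal | O=CCCOCc1ccccc1 | starting material
17 | vinylmagnesium bromide | C=C[Mg]Br | starting material
18 | racemic 5-(benzyloxy)pent-1-en-3-ol | OC(CCOCc1ccccc1)C=C | intermediate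
19 | (S)-5-(benzyloxy)pent-1-en-3-ol | O[C@@H](CCOCc1ccccc1)C=C | intermediate
20 | (3S,4E,10S,11R)-1-(benzyloxy)-10-methyl-11-(TBS-oxy)-11-(3-TBSO-5-MOMO-phenyl)undec-4-en-3-ol (ring B half) | O[C@@H](CCOCc1ccccc1)/C=C/CCCC[C@H](C)[C@@H](O[Si](C)(C)C(C)(C)C)c1cc(OCOC)cc(O[Si](C)(C)C(C)(C)C)c1 | intermediate
21 | open-chain aryl (E)-allyl ether, ether carbon R | C=CCCCC[C@H](C)[C@@H](O[Si](C)(C)C(C)(C)C)c1c(Br)c(O[C@H](CCOCc2ccccc2)/C=C/CCCC[C@H](C)[C@@H](O[Si](C)(C)C(C)(C)C)c2cc(OCOC)cc(O[Si](C)(C)C(C)(C)C)c2)cc(OCOC)c1Br | intermediate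
22 | ring A ortho-dienone (cyclohexa-2,4-dienone tautomer of 23) | C=CCCCC[C@H](C)[C@@H](O[Si](C)(C)C(C)(C)C)C1=C(Br)C(=O)[C@@H]([C@H](/C=C/CCOCc2ccccc2)CCCC[C@H](C)[C@@H](O[Si](C)(C)C(C)(C)C)c2cc(OCOC)cc(O[Si](C)(C)C(C)(C)C)c2)C(OCOC)=C1Br | intermediate
23 | ring A phenol, C20 (S) with (E)-4-(benzyloxy)but-1-enyl arm | C=CCCCC[C@H](C)[C@@H](O[Si](C)(C)C(C)(C)C)c1c(Br)c(O)c([C@H](/C=C/CCOCc2ccccc2)CCCC[C@H](C)[C@@H](O[Si](C)(C)C(C)(C)C)c2cc(OCOC)cc(O[Si](C)(C)C(C)(C)C)c2)c(OCOC)c1Br | intermediate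
24 | ring A bis-MOM ether of 23 | C=CCCCC[C@H](C)[C@@H](O[Si](C)(C)C(C)(C)C)c1c(Br)c(OCOC)c([C@H](/C=C/CCOCc2ccccc2)CCCC[C@H](C)[C@@H](O[Si](C)(C)C(C)(C)C)c2cc(OCOC)cc(O[Si](C)(C)C(C)(C)C)c2)c(OCOC)c1Br | intermediate
25 | ring B phenol | C=CCCCC[C@H](C)[C@@H](O[Si](C)(C)C(C)(C)C)c1c(Br)c(OCOC)c([C@H](/C=C/CCOCc2ccccc2)CCCC[C@H](C)[C@@H](O[Si](C)(C)C(C)(C)C)c2cc(O)cc(OCOC)c2)c(OCOC)c1Br | intermediate
26 | ring B 2,4-dibromophenol | C=CCCCC[C@H](C)[C@@H](O[Si](C)(C)C(C)(C)C)c1c(Br)c(OCOC)c([C@H](/C=C/CCOCc2ccccc2)CCCC[C@H](C)[C@@H](O[Si](C)(C)C(C)(C)C)c2c(Br)c(O)cc(OCOC)c2Br)c(OCOC)c1Br | intermediate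
27 | (R)-1,2-epoxybutane | CC[C@@H]1CO1 | starting material
28 | (R)-pent-1-en-3-ol | CC[C@@H](O)C=C | intermediate
29 | seco compound, (R,E)-allylic alcohol and ring B phenol | CC[C@@H](O)/C=C/CCCC[C@H](C)[C@@H](O[Si](C)(C)C(C)(C)C)c1c(Br)c(OCOC)c([C@H](/C=C/CCOCc2ccccc2)CCCC[C@H](C)[C@@H](O[Si](C)(C)C(C)(C)C)c2c(Br)c(O)cc(OCOC)c2Br)c(OCOC)c1Br | intermediate
30 | 24-membered macrocyclic aryl (E)-allyl ether (Cb S; 1R,2S,14R,15S,20S), key-step precursor | CC[C@H]1/C=C/CCCC[C@H](C)[C@@H](O[Si](C)(C)C(C)(C)C)c2c(Br)c(OCOC)c(c(OCOC)c2Br)[C@H](/C=C/CCOCc2ccccc2)CCCC[C@H](C)[C@@H](O[Si](C)(C)C(C)(C)C)c2c(Br)c(O1)cc(OCOC)c2Br | intermediate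
31 | ring B ortho-dienone (cyclohexa-2,4-dienone tautomer of 32) | CC/C=C/[C@H]1CCCC[C@H](C)[C@@H](O[Si](C)(C)C(C)(C)C)c2c(Br)c(OCOC)c(c(OCOC)c2Br)[C@H](/C=C/CCOCc2ccccc2)CCCC[C@H](C)[C@@H](O[Si](C)(C)C(C)(C)C)C2=C(Br)C(=O)[C@H]1C(OCOC)=C2Br | intermediate
32 | 22-membered [7.7]paracyclophane, (E)-but-1-enyl at C7 (7R), free ring B phenol, key-step product | CC/C=C/[C@H]1CCCC[C@H](C)[C@@H](O[Si](C)(C)C(C)(C)C)c2c(Br)c(OCOC)c(c(OCOC)c2Br)[C@H](/C=C/CCOCc2ccccc2)CCCC[C@H](C)[C@@H](O[Si](C)(C)C(C)(C)C)c2c(Br)c(O)c1c(OCOC)c2Br | intermediate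
33 | tetra-MOM paracyclophane diene | CC/C=C/[C@H]1CCCC[C@H](C)[C@@H](O[Si](C)(C)C(C)(C)C)c2c(Br)c(OCOC)c(c(OCOC)c2Br)[C@H](/C=C/CCOCc2ccccc2)CCCC[C@H](C)[C@@H](O[Si](C)(C)C(C)(C)C)c2c(Br)c(OCOC)c1c(OCOC)c2Br | intermediate
34 | saturated tetrabromide (7S,20S) | CCCC[C@H]1CCCC[C@H](C)[C@@H](O[Si](C)(C)C(C)(C)C)c2c(Br)c(OCOC)c(c(OCOC)c2Br)[C@H](CCCCOCc2ccccc2)CCCC[C@H](C)[C@@H](O[Si](C)(C)C(C)(C)C)c2c(Br)c(OCOC)c1c(OCOC)c2Br | intermediate
35 | bromine-free primary alcohol | CCCC[C@H]1CCCC[C@H](C)[C@@H](O[Si](C)(C)C(C)(C)C)c2cc(OCOC)c(c(OCOC)c2)[C@H](CCCCO)CCCC[C@H](C)[C@@H](O[Si](C)(C)C(C)(C)C)c2cc(OCOC)c1c(OCOC)c2 | intermediate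
36 | aldehyde | CCCC[C@H]1CCCC[C@H](C)[C@@H](O[Si](C)(C)C(C)(C)C)c2cc(OCOC)c(c(OCOC)c2)[C@H](CCCC=O)CCCC[C@H](C)[C@@H](O[Si](C)(C)C(C)(C)C)c2cc(OCOC)c1c(OCOC)c2 | intermediate
37 | (E)-hydrazone of 36 | CCCC[C@H]1CCCC[C@H](C)[C@@H](O[Si](C)(C)C(C)(C)C)c2cc(OCOC)c(c(OCOC)c2)[C@H](CCC/C=N/N)CCCC[C@H](C)[C@@H](O[Si](C)(C)C(C)(C)C)c2cc(OCOC)c1c(OCOC)c2 | intermediate
38 | gem-dichloride | CCCC[C@H]1CCCC[C@H](C)[C@@H](O[Si](C)(C)C(C)(C)C)c2cc(OCOC)c(c(OCOC)c2)[C@H](CCCC(Cl)Cl)CCCC[C@H](C)[C@@H](O[Si](C)(C)C(C)(C)C)c2cc(OCOC)c1c(OCOC)c2 | intermediate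
39 | C1,C14-diol | CCCC[C@H]1CCCC[C@H](C)[C@@H](O)c2cc(OCOC)c(c(OCOC)c2)[C@H](CCCC(Cl)Cl)CCCC[C@H](C)[C@@H](O)c2cc(OCOC)c1c(OCOC)c2 | intermediate
40 | bis(N-trichloroacetylcarbamate) | CCCC[C@H]1CCCC[C@H](C)[C@@H](OC(=O)NC(=O)C(Cl)(Cl)Cl)c2cc(OCOC)c(c(OCOC)c2)[C@H](CCCC(Cl)Cl)CCCC[C@H](C)[C@@H](OC(=O)NC(=O)C(Cl)(Cl)Cl)c2cc(OCOC)c1c(OCOC)c2 | intermediate
41 | bis(carbamate) tetra-MOM ether | CCCC[C@H]1CCCC[C@H](C)[C@@H](OC(N)=O)c2cc(OCOC)c(c(OCOC)c2)[C@H](CCCC(Cl)Cl)CCCC[C@H](C)[C@@H](OC(N)=O)c2cc(OCOC)c1c(OCOC)c2 | intermediate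
42 | CNP0135078.1 (1R,2S,7S,14R,15S,20S) | CCCC[C@H]1CCCC[C@H](C)[C@@H](OC(N)=O)c2cc(O)c(c(O)c2)[C@H](CCCC(Cl)Cl)CCCC[C@H](C)[C@@H](OC(N)=O)c2cc(O)c1c(O)c2 | target

**Step count**
Total step count: 29.
Longest linear sequence: 25 steps (steps 1–9, 13–17, 19–29).

**Steps most likely to fail**

Step 21. The tethers may keep C7 away from the open ring B carbon, so that the chair is reached only slowly.
- Possible failure processes: heterolysis of the allylic C–O bond (a dibromophenoxide leaves easily), the boat or axial-ethyl pathways (loss of chirality transfer), or a follow-up ene-type isomerisation of the product on long heating.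
- Fallback, known chemistry only, from 9 back to 34: the shift is run on an open chain as in step 14, and the 22-membered ring is closed afterwards by ring-closing metathesis at C3=C4.
- Dess–Martin oxidation of 9 gives the aldehyde F1, and Wittig methylenation (Ph3P=CH2) gives the truncated alkene F2.
- The operations of steps 8 and 9 turn F2 into the phenol F3 and the dibromophenol F4.
- The operations of steps 13 to 17, with 20 as partner, give in turn the open-chain ether F5, the ring A phenol F6, its MOM ether F7, the ring B phenol F8 and the ring B dibromophenol F9.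
- Cross metathesis of 28 with an excess of hexa-1,5-diene gives the dienol F10, which is joined to F9 by Mitsunobu inversion to give the second open-chain ether F11.
- Heating in PhNEt2 gives the ring B phenol F12, with C7 set as in 32, and MOMCl gives the tetraene F13.
- Ring-closing metathesis (second-generation Grubbs catalyst (H2IMes)(PCy3)Cl2Ru=CHPh, high dilution) between the vinyl group on C2 and the but-3-enyl arm on C7 gives the macrocyclic triene F14.
- Diimide as in step 23 saturates the three double bonds of F14 to give 34.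

Step 20. Oligomerisation may outrun ring closure. Attack at C7 (SN2′) or partial ionisation of the activated allylic alcohol would erode the constitution or configuration at Cb.
- Fallback from 26 and 28 back to 30: the O–Cb bond is made between two molecules, and the large ring is closed at the Ca=C7 double bond instead.
- Mitsunobu etherification of 26 with 28 (inversion) gives the pent-1-en-3-yl ether F15.
- Ring-closing metathesis of its two terminal alkenes at high dilution closes the 24-membered ring, and the E isomer is 30.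

Step 26. Azine formation, incomplete oxidation of the hydrazone, loss of HCl to a vinyl chloride, or chlorination of the electron-rich rings by the copper salt may lower the return.
- Fallback from 36 back to 38: the nitrogen-loss route is replaced by direct deoxygenative gem-dichlorination of the carbonyl group.
- The reagent is made from (PhO)3P and Cl2 (slight excess of phosphite) in CH2Cl2 at −78 °C. No new compound is formed on the way.

**Further compounds**
F1 | step 21 | (2R,3R)-2-methyl-3-(TBS-oxy)-3-(3-TBSO-5-MOMO-phenyl)propanal | O=C[C@H](C)[C@@H](O[Si](C)(C)C(C)(C)C)c1cc(OCOC)cc(O[Si](C)(C)C(C)(C)C)c1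
F2 | step 21 | (1R,2S)-2-methyl-1-(3-TBSO-5-MOMO-phenyl)but-3-enyl TBS ether | C=C[C@H](C)[C@@H](O[Si](C)(C)C(C)(C)C)c1cc(OCOC)cc(O[Si](C)(C)C(C)(C)C)c1
F3 | step 21 | 3-[(1R,2S)-2-methyl-1-(TBS-oxy)but-3-enyl]-5-(MOM-oxy)phenol | C=C[C@H](C)[C@@H](O[Si](C)(C)C(C)(C)C)c1cc(O)cc(OCOC)c1
F4 | step 21 | 2,4-dibromo-3-[(1R,2S)-2-methyl-1-(TBS-oxy)but-3-enyl]-5-(MOM-oxy)phenol | C=C[C@H](C)[C@@H](O[Si](C)(C)C(C)(C)C)c1c(Br)c(O)cc(OCOC)c1Br
F5 | step 21 | open-chain aryl allyl ether from F4 and 20 (ether carbon R) | C=C[C@H](C)[C@@H](O[Si](C)(C)C(C)(C)C)c1c(Br)c(O[C@H](CCOCc2ccccc2)/C=C/CCCC[C@H](C)[C@@H](O[Si](C)(C)C(C)(C)C)c2cc(OCOC)cc(O[Si](C)(C)C(C)(C)C)c2)cc(OCOC)c1Br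
F6 | step 21 | ring A phenol with C20 (S) | C=C[C@H](C)[C@@H](O[Si](C)(C)C(C)(C)C)c1c(Br)c(O)c([C@H](/C=C/CCOCc2ccccc2)CCCC[C@H](C)[C@@H](O[Si](C)(C)C(C)(C)C)c2cc(OCOC)cc(O[Si](C)(C)C(C)(C)C)c2)c(OCOC)c1Br
F7 | step 21 | ring A bis-MOM ether of F6 | C=C[C@H](C)[C@@H](O[Si](C)(C)C(C)(C)C)c1c(Br)c(OCOC)c([C@H](/C=C/CCOCc2ccccc2)CCCC[C@H](C)[C@@H](O[Si](C)(C)C(C)(C)C)c2cc(OCOC)cc(O[Si](C)(C)C(C)(C)C)c2)c(OCOC)c1Br
F8 | step 21 | ring B phenol | C=C[C@H](C)[C@@H](O[Si](C)(C)C(C)(C)C)c1c(Br)c(OCOC)c([C@H](/C=C/CCOCc2ccccc2)CCCC[C@H](C)[C@@H](O[Si](C)(C)C(C)(C)C)c2cc(O)cc(OCOC)c2)c(OCOC)c1Br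
F9 | step 21 | ring B dibromophenol | C=C[C@H](C)[C@@H](O[Si](C)(C)C(C)(C)C)c1c(Br)c(OCOC)c([C@H](/C=C/CCOCc2ccccc2)CCCC[C@H](C)[C@@H](O[Si](C)(C)C(C)(C)C)c2c(Br)c(O)cc(OCOC)c2Br)c(OCOC)c1Br
F10 | step 21 | (3R,4E)-nona-4,8-dien-3-ol | CC[C@@H](O)/C=C/CCC=C
F11 | step 21 | open-chain ring B aryl allyl ether (ether carbon S) | C=C[C@H](C)[C@@H](O[Si](C)(C)C(C)(C)C)c1c(Br)c(OCOC)c([C@H](/C=C/CCOCc2ccccc2)CCCC[C@H](C)[C@@H](O[Si](C)(C)C(C)(C)C)c2c(Br)c(O[C@@H](CC)/C=C/CCC=C)cc(OCOC)c2Br)c(OCOC)c1Br
F12 | step 21 | ring B phenol with C7 bearing (E)-but-1-enyl and but-3-enyl | C=C[C@H](C)[C@@H](O[Si](C)(C)C(C)(C)C)c1c(Br)c(OCOC)c([C@H](/C=C/CCOCc2ccccc2)CCCC[C@H](C)[C@@H](O[Si](C)(C)C(C)(C)C)c2c(Br)c(O)c([C@@H](/C=C/CC)CCC=C)c(OCOC)c2Br)c(OCOC)c1Br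
F13 | step 21 | tetra-MOM tetraene | C=C[C@H](C)[C@@H](O[Si](C)(C)C(C)(C)C)c1c(Br)c(OCOC)c([C@H](/C=C/CCOCc2ccccc2)CCCC[C@H](C)[C@@H](O[Si](C)(C)C(C)(C)C)c2c(Br)c(OCOC)c([C@@H](/C=C/CC)CCC=C)c(OCOC)c2Br)c(OCOC)c1Br
F14 | step 21 | 22-membered macrocyclic triene with C3=C4 double bond | CC/C=C/[C@H]1CC/C=C/[C@H](C)[C@@H](O[Si](C)(C)C(C)(C)C)c2c(Br)c(OCOC)c(c(OCOC)c2Br)[C@H](/C=C/CCOCc2ccccc2)CCCC[C@H](C)[C@@H](O[Si](C)(C)C(C)(C)C)c2c(Br)c(OCOC)c1c(OCOC)c2Br
F15 | step 20 | ring B (S)-pent-1-en-3-yl ether of 26 | C=CCCCC[C@H](C)[C@@H](O[Si](C)(C)C(C)(C)C)c1c(Br)c(OCOC)c([C@H](/C=C/CCOCc2ccccc2)CCCC[C@H](C)[C@@H](O[Si](C)(C)C(C)(C)C)c2c(Br)c(O[C@@H](CC)C=C)cc(OCOC)c2Br)c(OCOC)c1Br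
F0 | step 26 | none | none
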